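**Plan**
- Hardest feature: C2 of the 2H-pyran ring is fully substituted (O1, CH3, C3=C4, C1'H2). Its CH3 and CH2R arms are almost alike, and C2 racemises through any free o-quinone methide.
- Cuts: O1–C2 and C1'–C2' together (key step), then Cα=Cβ of the enone (aldol), C4–C4a (cross-coupling) and the C6–acetyl bond. The C5 and C8 OH groups are carried as OMe.
- Enabling feature: C2–C3–C4 is an allyl unit ending on C4a, ortho to the O1-bearing C8a, and C1' lies between C2 and the sp2 carbon C2'. C2/C1' can therefore be the C=CH2 end of an (E)-3-methylbutadienyl phenol that takes up an alkenyl–Pd, and O1 then closes the π-allyl.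
- Forward order: acetyl, then iodine, onto 2,5-dimethoxyphenol; then the dienyl arm; then pyran ring, whole side chain and C2 in one Pd cascade; then the chalcone. The hydroquinone is released last by Ce(IV)/dithionite, which works because C5–O and C8–O are para.
- Stereochemistry: C2 comes from face-selective migratory insertion under a chiral Pd–phosphoramidite, which distinguishes CH3 from styryl on a C=CH2 rather than CH3 from CH2R. The C2'=C3' E geometry comes from the vinyl iodide, and the enone E geometry from the condensation.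

Key step: step 6

Numbering: chromene O1, C2–C4, C4a, C5–C8, C8a; side chain C1'–C4'. The target stereocentre is (S).
Assumption: the sense of induction of the ligand L* in step 6 cannot be predicted safely. The antipode that leads to (S)-11 is to be fixed in a trial run; both antipodes are accessible from (R)- and (S)-H8-BINOL.

Step 1
Reactants: 1 2,5-dimethoxyphenol
Product: 3 1-(4-hydroxy-2,5-dimethoxyphenyl)ethan-1-one, via 2,5-dimethoxyphenyl acetate 2 (not isolated)
Conditions: Ac2O (1.1 equiv), MeSO3H, 0 to 40 °C
Reagents that add atoms: acetic anhydride CC(=O)OC(C)=O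
Why: O-acetylation followed by para-selective Fries rearrangement (Friedel–Crafts acylation) should place the acetyl group para to OH and ortho to a methoxy group, which is the site that 1,2,4-trioxygenated benzenes normally use and the less hindered of the two doubly activated positions.

Step 2
Reactants: 3 1-(4-hydroxy-2,5-dimethoxyphenyl)ethan-1-one
Product: 4 1-(4-hydroxy-3-iodo-2,5-dimethoxyphenyl)ethan-1-one
Conditions: NIS (1.05 equiv), TsOH·H2O (10 mol %), MeCN, 0 °C to rt
Reagents that add atoms: N-iodosuccinimide O=C1CCC(=O)N1I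
Why: Electrophilic aromatic iodination should go to the only free position ortho to the phenol OH, which is also ortho to OMe and meta to acetyl, whereas the other free CH is ortho to the deactivating acetyl group.

Step 3
Reactants: 5 2-methylbut-1-en-3-yne
Product: 6 (E)-4,4,5,5-tetramethyl-2-(3-methylbuta-1,3-dien-1-yl)-1,3,2-dioxaborolane
Conditions: HBpin (1.05 equiv), Cp2ZrHCl (5 mol %), Et3N (5 mol %), CH2Cl2, rt, sealed vessel
Reagents that add atoms: pinacolborane [H]B1OC(C)(C)C(C)(C)O1
Why: Zirconocene-hydride-catalysed syn-hydroboration selects the terminal alkyne over the 1,1-disubstituted alkene and gives the (E)-1-alkenylboronate.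

Step 4
Reactants: 4 1-(4-hydroxy-3-iodo-2,5-dimethoxyphenyl)ethan-1-one; 6 (E)-dienyl pinacol boronate
Product: 7 1-{4-hydroxy-2,5-dimethoxy-3-[(1E)-3-methylbuta-1,3-dien-1-yl]phenyl}ethan-1-one
Conditions: Pd(OAc)2 (3 mol %), SPhos (6 mol %), K3PO4 (3 equiv), 6 (1.3 equiv), THF/H2O 10:1, 45 °C, degassed, dark; product kept away from acid and light
Reagents that add atoms: none
Why: Suzuki–Miyaura coupling with a dialkylbiarylphosphine ligand tolerates free phenols and di-ortho-substituted aryl iodides and retains the E geometry of the alkenylboronate.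

Step 5
Reactants: 8 2-methylbut-3-yn-2-ol
Product: 10 (E)-4-iodo-2-methylbut-3-en-2-ol, via (E)-2-methyl-4-(tributylstannyl)but-3-en-2-ol 9 (not isolated)
Conditions: Bu3SnH (1.05 equiv), PdCl2(PPh3)2 (1 mol %), THF, 0 °C to rt; then I2 (1.05 equiv), 0 °C
Reagents that add atoms: iodine II; tributyltin hydride CCCC[SnH](CCCC)CCCC (tin stays only in 9)
Why: Pd-catalysed syn-hydrostannation of a terminal alkyne next to a bulky tertiary carbinol places tin on the terminal carbon with E geometry, and iododestannylation proceeds with retention.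

Step 6
Reactants: 7 (E)-dienyl phenol; 10 (E)-4-iodo-2-methylbut-3-en-2-ol
Product: 11 1-{(2S)-2-[(2E)-4-hydroxy-4-methylpent-2-en-1-yl]-5,8-dimethoxy-2-methyl-2H-chromen-6-yl}ethan-1-one
Conditions: Pd2(dba)3·CHCl3 (2.5 mol %), H8-BINOL-derived phosphoramidite L* (11 mol %), K2CO3 (2 equiv), 10 (1.3 equiv), MTBE/1,4-dioxane, 0.02 M, 45 °C, Ar, dark
Reagents that add atoms: none
Why: Proposed new method: Pd(0)L* adds oxidatively to the C–I bond of 10, the (E)-alkenyl–Pd(II) inserts the terminal C2=C1'H2 bond of 7 with C2' going to C1' and Pd to C2, the resulting η3-allyl over C2–C3–C4 moves its aryl group from syn to anti by σ-bonding at benzylic C4 and rotation about C3–C4, and the phenoxide O1 then attacks C2 with release of Pd(0). The closest known reaction types are the enantioselective Heck/Tsuji–Trost (Larock-type) carbo-heterofunctionalisation of 1,3-dienes with aryl or alkenyl halides and the Pd-catalysed asymmetric cyclisation of (E)-o-hydroxycinnamyl esters to 2H-chromenes, which already contains the syn-to-anti step; new is their union on a 3-methyldienyl phenol so that a fully substituted C2 results. The pyran ring closes by 6-endo-trig allylic etherification at the distal allyl terminus C2, attack at C4 being excluded because it would give a four-membered ring. C2 is controlled by the ligand at the insertion, where the two faces of a C=CH2 group flanked by CH3 and a bulky styryl arm are told apart, and since π–σ–π events can change the Pd-bound face of C2 only together with the syn/anti position of the aryl group, each insertion face of geometrically pure (E)-7 leads to one enantiomer only. The step needs insertion at the terminal alkene (C3=C4 is shielded by the 2,6-disubstituted aryl group), ring closure faster than β-hydride loss from C1' (secured by the intramolecular phenoxide of a phenol acidified by the para acetyl group, with high dilution against intermolecular O-allylation), and closure through O1 only (O5 and O8 are methylated, and the tertiary OH of 10 cannot reach C2 across the E double bond). The para acetyl group should also disfavour loss of Pd(0) to a free o-quinone methide, whose electrocyclisation would escape catalyst control.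

Step 7
Reactants: 11 (S)-6-acetylchromene; 12 benzaldehyde
Product: 13 (2E)-1-{(2S)-2-[(2E)-4-hydroxy-4-methylpent-2-en-1-yl]-5,8-dimethoxy-2-methyl-2H-chromen-6-yl}-3-phenylprop-2-en-1-one
Conditions: 12 (1.2 equiv), KOH, EtOH, 0 °C to rt, Ar, dark
Reagents that add atoms: none
Why: Claisen–Schmidt condensation of an aryl methyl ketone without a free phenol gives the (E)-enone under thermodynamic control, and base affects neither the chromene, the tertiary alcohol nor C2, which has no acidifying relationship to the carbonyl group.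

Step 8
Reactants: 13 (S)-chalcone dimethyl ether
Product: 15 (2E)-1-{(2S)-5,8-dihydroxy-2-[(2E)-4-hydroxy-4-methylpent-2-en-1-yl]-2-methyl-2H-chromen-6-yl}-3-phenylprop-2-en-1-one, via (2S)-2-[(2E)-4-hydroxy-4-methylpent-2-en-1-yl]-2-methyl-6-[(2E)-3-phenylprop-2-enoyl]-2H-chromene-5,8-dione 14 (not isolated)
Conditions: (NH4)2Ce(NO3)6 (2.3 equiv), MeCN/H2O 3:1, −5 to 0 °C, at most 10 min, dark; then poured into aq Na2S2O4/EtOAc, 0 °C, Ar
Reagents that add atoms: water O (the two quinone oxygens of 14, hence the C5 and C8 oxygens of 15)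
Why: Ce(IV) oxidative demethylation of the para C5/C8 dimethoxy pair to the p-quinone with immediate dithionite reduction is the standard Lewis-acid-free release of a hydroquinone from its dimethyl ether and leaves the O1–C2 bond, and thus the stereocentre, untouched.

**Compound list**
1 | 2,5-dimethoxyphenol | COc1ccc(OC)c(O)c1 | starting material
2 | 2,5-dimethoxyphenyl acetate | COc1ccc(OC)c(OC(C)=O)c1 | intermediate
3 | 1-(4-hydroxy-2,5-dimethoxyphenyl)ethan-1-one | CC(=O)c1cc(OC)c(O)cc1OC | intermediate
4 | 1-(4-hydroxy-3-iodo-2,5-dimethoxyphenyl)ethan-1-one | CC(=O)c1cc(OC)c(O)c(I)c1OC | intermediate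
5 | 2-methylbut-1-en-3-yne | C=C(C)C#C | starting material
6 | (E)-4,4,5,5-tetramethyl-2-(3-methylbuta-1,3-dien-1-yl)-1,3,2-dioxaborolane | C=C(C)/C=C/B1OC(C)(C)C(C)(C)O1 | intermediate
7 | 1-{4-hydroxy-2,5-dimethoxy-3-[(1E)-3-methylbuta-1,3-dien-1-yl]phenyl}ethan-1-one | CC(=O)c1cc(OC)c(O)c(/C=C/C(C)=C)c1OC | intermediate
8 | 2-methylbut-3-yn-2-ol | CC(C)(O)C#C | starting material
9 | (E)-2-methyl-4-(tributylstannyl)but-3-en-2-ol | CCCC[Sn](CCCC)(CCCC)/C=C/C(C)(C)O | intermediate
10 | (E)-4-iodo-2-methylbut-3-en-2-ol | CC(C)(O)/C=C/I | intermediate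
11 | 1-{(2S)-2-[(2E)-4-hydroxy-4-methylpent-2-en-1-yl]-5,8-dimethoxy-2-methyl-2H-chromen-6-yl}ethan-1-one | CC(C)(O)/C=C/C[C@@]1(C)C=Cc2c(OC)c(C(C)=O)cc(OC)c2O1 | intermediate
12 | benzaldehyde | O=Cc1ccccc1 | starting material
13 | (2E)-1-{(2S)-2-[(2E)-4-hydroxy-4-methylpent-2-en-1-yl]-5,8-dimethoxy-2-methyl-2H-chromen-6-yl}-3-phenylprop-2-en-1-one | CC(C)(O)/C=C/C[C@@]1(C)C=Cc2c(OC)c(C(=O)/C=C/c3ccccc3)cc(OC)c2O1 | intermediate
14 | (2S)-2-[(2E)-4-hydroxy-4-methylpent-2-en-1-yl]-2-methyl-6-[(2E)-3-phenylprop-2-enoyl]-2H-chromene-5,8-dione | CC(C)(O)/C=C/C[C@@]1(C)C=CC2=C(O1)C(=O)C=C(C(=O)/C=C/c3ccccc3)C2=O | intermediate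
15 | (2E)-1-{(2S)-5,8-dihydroxy-2-[(2E)-4-hydroxy-4-methylpent-2-en-1-yl]-2-methyl-2H-chromen-6-yl}-3-phenylprop-2-en-1-one | CC(C)(O)/C=C/C[C@@]1(C)C=Cc2c(O)c(C(=O)/C=C/c3ccccc3)cc(O)c2O1 | target

Total step count: 8. Longest linear sequence: 6 (steps 1, 2, 4, 6, 7, 8).

**Steps most likely to fail**

1. Step 6 (bears the label).
- β-Hydride loss from C1' or from the C2 methyl group may outrun ring closure.
- The syn-to-anti isomerisation may be slow, so that intermolecular O-allylation takes over.
- Pd(0) may leave the allyl/phenoxide zwitterion, so that the ring closes without catalyst control. Alternatively, the face selectivity of the insertion may be poor. Either would lower the enantiomeric purity.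
- Fallback, known chemistry, from 4 back to 11. Suzuki vinylation of 4 with potassium vinyltrifluoroborate (K2CO3) should give 1-(3-ethenyl-4-hydroxy-2,5-dimethoxyphenyl)ethan-1-one F1.
- Geraniol and methyl chloroformate give geranyl methyl carbonate F2.
- Pd-catalysed asymmetric allylic O-alkylation of F1 with F2 (DACH-phenyl bis(2-diphenylphosphinobenzamide) ligand, antipode chosen for S) should give the branched tertiary ether 1-(4-{[(3S)-3,7-dimethylocta-1,6-dien-3-yl]oxy}-3-ethenyl-2,5-dimethoxyphenyl)ethan-1-one F3.
- Ring-closing metathesis (second-generation Ru–NHC benzylidene catalyst, initiation at the styrene) joins the styrene and the vinyl group to 1-[(2S)-5,8-dimethoxy-2-methyl-2-(4-methylpent-3-en-1-yl)-2H-chromen-6-yl]ethan-1-one F4.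
- Markovnikov hydroxyselenation of the trisubstituted alkene (PhSeCl, MeCN/H2O) gives 1-{(2S)-2-[4-hydroxy-4-methyl-3-(phenylselanyl)pentyl]-5,8-dimethoxy-2-methyl-2H-chromen-6-yl}ethan-1-one F5.
- H2O2 oxidation of F5 with syn-elimination away from the carbinol carbon gives 11.

2. Step 8.
- Oxidation may attack the C3=C4 bond or the enone.
- The acidic Ce(IV) medium may ionise or transpose the tertiary allylic alcohol.
- Nucleophiles may add to the very electrophilic cinnamoylquinone before it is reduced.
- Fallback, from 11 back to 15: the hydroquinone is released before the enone exists, so that no cinnamoylquinone is ever formed.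
- Ce(IV) oxidation of 11 gives (2S)-6-acetyl-2-[(2E)-4-hydroxy-4-methylpent-2-en-1-yl]-2-methyl-2H-chromene-5,8-dione F6, which is reduced at once with dithionite to 1-{(2S)-5,8-dihydroxy-2-[(2E)-4-hydroxy-4-methylpent-2-en-1-yl]-2-methyl-2H-chromen-6-yl}ethan-1-one F7.
- Claisen–Schmidt condensation of the free 2',5'-dihydroxyacetophenone unit of F7 with 12 (excess KOH, EtOH, strictly under Ar) then gives 15.

3. Step 4.
- Transmetalation at the di-ortho-substituted aryl–Pd may be slow.
- The dienylboronate may protodeboronate.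
- The diene product may be consumed by remaining aryl–Pd in a Heck/allylic etherification side cascade.
- Fallback, from 3 back to 7: the C3=C4 bond is made by olefination instead of making the C4–C4a bond by coupling.
- Chloromethylation of 3 (paraformaldehyde, conc. HCl) at the only activated position gives 1-[3-(chloromethyl)-4-hydroxy-2,5-dimethoxyphenyl]ethan-1-one F8.
- PPh3 converts F8 into (3-acetyl-6-hydroxy-2,5-dimethoxybenzyl)triphenylphosphonium chloride F9.
- The weakly basic benzylic ylide of F9 (K2CO3, CH2Cl2/H2O) undergoes a Wittig reaction with methacrolein without touching the methyl ketone, and the E isomer 7 is separated.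

Further compounds
F1 | step 6 | 1-(3-ethenyl-4-hydroxy-2,5-dimethoxyphenyl)ethan-1-one | CC(=O)c1cc(OC)c(O)c(C=C)c1OC
F2 | step 6 | (2E)-3,7-dimethylocta-2,6-dien-1-yl methyl carbonate (geranyl methyl carbonate) | CC(C)=CCC/C(C)=C/COC(=O)OC
F3 | step 6 | 1-(4-{[(3S)-3,7-dimethylocta-1,6-dien-3-yl]oxy}-3-ethenyl-2,5-dimethoxyphenyl)ethan-1-one | CC(C)=CCC[C@@](C)(C=C)Oc1c(C=C)c(OC)c(C(C)=O)cc1OC
F4 | step 6 | 1-[(2S)-5,8-dimethoxy-2-methyl-2-(4-methylpent-3-en-1-yl)-2H-chromen-6-yl]ethan-1-one | CC(C)=CCC[C@@]1(C)C=Cc2c(OC)c(C(C)=O)cc(OC)c2O1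
F5 | step 6 | 1-{(2S)-2-[4-hydroxy-4-methyl-3-(phenylselanyl)pentyl]-5,8-dimethoxy-2-methyl-2H-chromen-6-yl}ethan-1-one (both configurations at C3') | CC(C)(O)C(CC[C@@]1(C)C=Cc2c(OC)c(C(C)=O)cc(OC)c2O1)[Se]c1ccccc1
F6 | step 8 | (2S)-6-acetyl-2-[(2E)-4-hydroxy-4-methylpent-2-en-1-yl]-2-methyl-2H-chromene-5,8-dione | CC(C)(O)/C=C/C[C@@]1(C)C=CC2=C(O1)C(=O)C=C(C(C)=O)C2=O
F7 | step 8 | 1-{(2S)-5,8-dihydroxy-2-[(2E)-4-hydroxy-4-methylpent-2-en-1-yl]-2-methyl-2H-chromen-6-yl}ethan-1-one | CC(C)(O)/C=C/C[C@@]1(C)C=Cc2c(O)c(C(C)=O)cc(O)c2O1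
F8 | step 4 | 1-[3-(chloromethyl)-4-hydroxy-2,5-dimethoxyphenyl]ethan-1-one | CC(=O)c1cc(OC)c(O)c(CCl)c1OC
F9 | step 4 | (3-acetyl-6-hydroxy-2,5-dimethoxybenzyl)triphenylphosphonium chloride | CC(=O)c1cc(OC)c(O)c(C[P+](c2ccccc2)(c2ccccc2)c2ccccc2)c1OC.[Cl-]
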